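**Plan**

- Retrosynthesis, cut 1: the coumarin pyranone ring is opened at C3=C4 and O1–C2 (Knoevenagel–lactonisation). This gives the masked salicylaldehyde 10 and the pyranylacetate 15.
- Cut 2: the dihydropyranone of 15 is opened at C4'–C5' and O1'–C6'. The arc O1'–C2'(H)(CH3)–C3'H2–C4'(=O) is an intact 4-methyloxetan-2-one, and C5'=C6' is the enol ether of a 1,3-dicarbonyl. The six-membered ring is therefore the β-lactone with two acetoacetate carbons (C4, C3) inserted into its acyl–oxygen bond; acetoacetate C2/C1 become coumarin C3/C2.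
- Cut 3: the arene is taken back through C4 of the coumarin (orthoformate carbon), the two O-methyls, the benzylic C–CH3 bond (epoxide opening), the epoxide, the propenyl C=C and the C6 methyl to 3,5-dimethoxy-4-methylbenzaldehyde.
- Forward order: side chain on the arene, then a temporary isochromene ring that carries the formyl carbon and masks the side-chain hydroxyl (step 6). Separately oxetanone → dihydropyranone (step 7). The coumarin ring is closed last (step 8), which opens the temporary ring again.
- Stereochemistry: C2' comes from (R)-β-butyrolactone, whose C–O bond is never broken. The side chain comes from a Shi epoxidation (both centres, S,S) followed by anti SN2 opening by methyl at the benzylic carbon, which gives the (2R,3S)-3-hydroxybutan-2-yl group.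

Key step: step 7

Remark: 3,5-dimethoxy-4-methylbenzaldehyde, (R)-β-butyrolactone, methyl acetoacetate, the ethyl phenyltetrazolyl sulfone and the L-fructose-derived (enantiomeric) Shi ketone are taken as catalogue chemicals; compound 10 is written as the quinone methide, the dehydrated form of its lactol/hydroxy-aldehyde.

**Route**

Step 1
Reactants: 1 3,5-dimethoxy-4-methylbenzaldehyde
Product: 5 3,5-dimethoxy-2,4-dimethylbenzaldehyde, via lithium α-amino alkoxide 2 (not isolated), via ortho-lithiated alkoxide 3 (not isolated), via C-methylated alkoxide 4 (not isolated)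
Conditions: LiN(Me)CH2CH2NMe2 (from Me2NCH2CH2NHMe, n-BuLi), THF, −20 °C; n-BuLi, −20 °C; MeI, −78 °C → rt; aq. NH4Cl
Reagents that add atoms: iodomethane, CI
Why: Directed ortho-metalation with in-situ protection of the aldehyde as its α-amino alkoxide: this group and the flanking methoxy jointly direct lithiation to C2 (the two ortho sites are equivalent), iodomethane traps the aryllithium and aqueous work-up releases the aldehyde.

Step 2
Reactants: 5 3,5-dimethoxy-2,4-dimethylbenzaldehyde
Product: 6 1,3-dimethoxy-2,4-dimethyl-5-[(1E)-prop-1-en-1-yl]benzene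
Conditions: 5-(ethylsulfonyl)-1-phenyl-1H-tetrazole, KHMDS, DME, −60 °C → rt
Reagents that add atoms: 5-(ethylsulfonyl)-1-phenyl-1H-tetrazole, CCS(=O)(=O)c1nnnn1-c1ccccc1
Why: Julia–Kocienski olefination, which with an aryl aldehyde and the potassium sulfonyl anion in DME should deliver the (E)-propenylarene through Smiles rearrangement and anti elimination.

Step 3
Reactants: 6 1,3-dimethoxy-2,4-dimethyl-5-[(1E)-prop-1-en-1-yl]benzene
Product: 7 (2S,3S)-2-(3,5-dimethoxy-2,4-dimethylphenyl)-3-methyloxirane
Conditions: ent-Shi ketone (L-fructose-derived, 30 mol %), Oxone, K2CO3, Bu4NHSO4, MeCN–DMM / aq. Na2B4O7–EDTA buffer, 0 °C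
Reagents that add atoms: potassium peroxymonosulfate (Oxone), [K+].[O-]S(=O)(=O)OO
Why: Shi asymmetric epoxidation of a trans-β-methylstyrene; the chiral dioxirane transfers oxygen through the spiro transition state, and the enantiomer of the usual ketone (which gives R,R epoxides) should set both centres as S,S.

Step 4
Reactants: 7 (2S,3S)-2-(3,5-dimethoxy-2,4-dimethylphenyl)-3-methyloxirane
Product: 8 (2S,3R)-3-(3,5-dimethoxy-2,4-dimethylphenyl)butan-2-ol
Conditions: Me2CuLi (from MeLi, CuI), Et2O, −40 → 0 °C; aq. NH4Cl/NH3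
Reagents that add atoms: lithium dimethylcuprate, [Li+].C[Cu-]C
Why: SN2 opening of the epoxide by an organocuprate at the electronically activated benzylic carbon with inversion, the carbinol carbon being untouched, so the trans-(S,S)-epoxide should give the threo (2S,3R) alcohol.

Step 5
Reactants: 8 (2S,3R)-3-(3,5-dimethoxy-2,4-dimethylphenyl)butan-2-ol
Product: 9 5-[(2R,3S)-3-hydroxybutan-2-yl]-2,4-dimethylbenzene-1,3-diol
Conditions: BBr3 (4 equiv), CH2Cl2, −78 → 0 °C; MeOH, then H2O
Reagents that add atoms: none
Why: Lewis-acid cleavage of both aryl methyl ethers (BBr3 demethylation), kept at or below 0 °C so that the secondary alcohol is carried as its borate and neither stereocentre is touched.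

Step 6
Reactants: 9 5-[(2R,3S)-3-hydroxybutan-2-yl]-2,4-dimethylbenzene-1,3-diol
Product: 10 (3S,4R)-8-hydroxy-3,4,5,7-tetramethyl-4,6-dihydro-3H-isochromen-6-one
Conditions: HC(OEt)3 (excess), TFA, CH2Cl2, 0 °C → rt; aq. NaHCO3
Reagents that add atoms: triethyl orthoformate, CCOC(OCC)OCC
Why: Orthoformate formylation of the resorcinol at its only free ring position (ortho and para to the hydroxyls) with capture by the side-chain hydroxyl (oxa-Pictet–Spengler-type closure) and loss of ethanol to the para-quinone methide, a closure with close precedent on 5-(3-hydroxybutan-2-yl)resorcinols; no stereocentre is involved.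

Step 7
Reactants: 11 methyl acetoacetate; 12 (R)-β-butyrolactone [(4R)-4-methyloxetan-2-one]
Product: 15 methyl 2-[(2R)-2-methyl-4-oxo-3,4-dihydro-2H-pyran-6-yl]acetate, via acetoacetate dianion 13 (not isolated), via hydroxy diketo ester 14 (not isolated)
Conditions: 11 (2.2 equiv), NaH then n-BuLi, THF, 0 °C; 12 (1 equiv), −78 → −20 °C; 2 M HCl; crude 14, TsOH·H2O (cat.), CH2Cl2, rt
Reagents that add atoms: none
Why: The γ-carbon of dianion 13 adds to the lactone carbonyl of 12, the strained tetrahedral intermediate collapses by acyl–oxygen cleavage to the 3,5-dioxo ester alkoxide (14 after protonation), and under acid the liberated C7 hydroxyl returns to the C3 ketone and water is lost, so the ring oxygen has moved from the acyl carbon to a carbon two atoms further and the four-membered lactone has become the six-membered vinylogous ester, a two-carbon ring expansion. The closest known reaction types are the Claisen-type acylation of β-keto ester dianions by esters, the acyl-selective opening of β-lactones by lithium enolates, and the acid cyclodehydration of 5-hydroxy-1,3-diketones to 2,3-dihydro-4H-pyran-4-ones. The ring closes in a 6-exo-trig mode (hydroxyl oxygen onto the ketone carbonyl), followed by dehydration to the endocyclic enol ether. No stereocentre is created: C2' is the carbinol carbon of (R)-12, whose C–O bond is never broken, so its configuration is retained. The step needs acyl over alkyl C–O attack (a hard lithium carbanion at low temperature against a secondary SN2 site), γ over α reactivity of 11 (secured by the dianion), and protection against over-addition (the product 1,3-diketone is deprotonated at once, hence two equivalents of 13); closure onto C3 is the only six-membered option, the alternatives being a four-membered hemiketal or an eight-membered lactone.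

Step 8
Reactants: 10 (3S,4R)-8-hydroxy-3,4,5,7-tetramethyl-4,6-dihydro-3H-isochromen-6-one; 15 methyl 2-[(2R)-2-methyl-4-oxo-3,4-dihydro-2H-pyran-6-yl]acetate
Product: 18 7-hydroxy-5-[(2R,3S)-3-hydroxybutan-2-yl]-6,8-dimethyl-3-[(2R)-2-methyl-4-oxo-3,4-dihydro-2H-pyran-6-yl]-2H-chromen-2-one, via isochroman adduct 16 (not isolated), via arylidene ester 17 (not isolated)
Conditions: piperidine (0.2 equiv), AcOH (0.2 equiv), EtOH, rt → 50 °C
Reagents that add atoms: none
Why: Knoevenagel-type condensation–lactonisation (coumarin synthesis) in which the glutaconate-like carbanion of 15 (CH2 between the ester and the vinylogous ketone) adds to C1 of the quinone methide, base-induced β-elimination of the ring oxygen (retro-oxa-Michael) opens the temporary isochroman ring to the arylidene ester, and the ortho phenol closes the lactone with loss of methanol, the coumarin being the sink; no stereocentre is formed and the buffered catalytic base is chosen to leave C2' untouched.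

**Compound list**

1 | 3,5-dimethoxy-4-methylbenzaldehyde | COc1cc(C=O)cc(OC)c1C | starting material
2 | lithium (3,5-dimethoxy-4-methylphenyl){[2-(dimethylamino)ethyl](methyl)amino}methanolate | [Li+].COc1cc(C([O-])N(C)CCN(C)C)cc(OC)c1C | intermediate
3 | lithium {[2-(dimethylamino)ethyl](methyl)amino}(2-lithio-3,5-dimethoxy-4-methylphenyl)methanolate | [Li+].[Li]c1c(C([O-])N(C)CCN(C)C)cc(OC)c(C)c1OC | intermediate
4 | lithium {[2-(dimethylamino)ethyl](methyl)amino}(3,5-dimethoxy-2,4-dimethylphenyl)methanolate | [Li+].Cc1c(C([O-])N(C)CCN(C)C)cc(OC)c(C)c1OC | intermediate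
5 | 3,5-dimethoxy-2,4-dimethylbenzaldehyde | Cc1c(C=O)cc(OC)c(C)c1OC | intermediate
6 | 1,3-dimethoxy-2,4-dimethyl-5-[(1E)-prop-1-en-1-yl]benzene | C/C=C/c1cc(OC)c(C)c(OC)c1C | intermediate
7 | (2S,3S)-2-(3,5-dimethoxy-2,4-dimethylphenyl)-3-methyloxirane | C[C@@H]1O[C@H]1c2cc(OC)c(C)c(OC)c2C | intermediate
8 | (2S,3R)-3-(3,5-dimethoxy-2,4-dimethylphenyl)butan-2-ol | COc1cc([C@@H](C)[C@H](C)O)c(C)c(OC)c1C | intermediate
9 | 5-[(2R,3S)-3-hydroxybutan-2-yl]-2,4-dimethylbenzene-1,3-diol | Oc1cc([C@@H](C)[C@H](C)O)c(C)c(O)c1C | intermediate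
10 | (3S,4R)-8-hydroxy-3,4,5,7-tetramethyl-4,6-dihydro-3H-isochromen-6-one | CC1=C(O)C2=CO[C@@H](C)[C@H](C)C2=C(C)C1=O | intermediate
11 | methyl acetoacetate (methyl 3-oxobutanoate) | CC(=O)CC(=O)OC | starting material
12 | (R)-β-butyrolactone, (4R)-4-methyloxetan-2-one | C[C@@H]1CC(=O)O1 | starting material
13 | sodium lithium 1-methoxybuta-1,3-diene-1,3-bis(olate) (dianion of 11) | [Na+].[Li+].COC([O-])=CC([O-])=C | intermediate
14 | methyl (7R)-7-hydroxy-3,5-dioxooctanoate | COC(=O)CC(=O)CC(=O)C[C@@H](C)O | intermediate
15 | methyl 2-[(2R)-2-methyl-4-oxo-3,4-dihydro-2H-pyran-6-yl]acetate | COC(=O)CC1=CC(=O)C[C@@H](C)O1 | intermediate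
16 | methyl 2-[(3S,4R)-6,8-dihydroxy-3,4,5,7-tetramethyl-3,4-dihydro-1H-isochromen-1-yl]-2-[(2R)-2-methyl-4-oxo-3,4-dihydro-2H-pyran-6-yl]acetate (C1 and the α-carbon unassigned) | COC(=O)C(C1=CC(=O)C[C@@H](C)O1)C1O[C@@H](C)[C@H](C)c2c(C)c(O)c(C)c(O)c21 | intermediate
17 | methyl 3-{2,4-dihydroxy-6-[(2R,3S)-3-hydroxybutan-2-yl]-3,5-dimethylphenyl}-2-[(2R)-2-methyl-4-oxo-3,4-dihydro-2H-pyran-6-yl]prop-2-enoate (alkene geometry unassigned) | COC(=O)C(=Cc1c(O)c(C)c(O)c(C)c1[C@@H](C)[C@H](C)O)C1=CC(=O)C[C@@H](C)O1 | intermediate
18 | 7-hydroxy-5-[(2R,3S)-3-hydroxybutan-2-yl]-6,8-dimethyl-3-[(2R)-2-methyl-4-oxo-3,4-dihydro-2H-pyran-6-yl]-2H-chromen-2-one | Cc1c(O)c(C)c2oc(=O)c(C3=CC(=O)C[C@@H](C)O3)cc2c1[C@@H](C)[C@H](C)O | target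

**Count and risks**

Total step count: 8. Longest linear sequence: 7 (steps 1–6, then 8); step 7 is a one-step branch.

Steps most likely to fail:

1. Step 8. The ambident carbanion of 15 may react through ring carbon C5' instead of the exocyclic CH2, the isochroman adduct may stall before ring opening and lactonisation, and base may open the dihydropyranone by retro-oxa-Michael reaction with erosion of configuration at C2'. The fallback sets out from 10 (with 11 and 12) and comes back at 18. Compound 10 is condensed with methyl acetoacetate 11 (piperidinium acetate, EtOH), a nucleophile with a single reactive carbon, to give 3-acetyl-7-hydroxy-5-[(2R,3S)-3-hydroxybutan-2-yl]-6,8-dimethyl-2H-chromen-2-one F1. Both hydroxyls are silylated (TBSCl, imidazole, DMF) to 3-acetyl-7-[(tert-butyldimethylsilyl)oxy]-5-{(2R,3S)-3-[(tert-butyldimethylsilyl)oxy]butan-2-yl}-6,8-dimethyl-2H-chromen-2-one F2. Its lithium enolate (LiHMDS, THF, −78 °C; C4 is shielded by the peri substituent) is acylated by lactone 12 to 7-[(tert-butyldimethylsilyl)oxy]-5-{(2R,3S)-3-[(tert-butyldimethylsilyl)oxy]butan-2-yl}-3-[(5R)-5-hydroxy-3-oxohexanoyl]-6,8-dimethyl-2H-chromen-2-one F3. Aqueous HF in MeCN then cyclodehydrates and desilylates to 18, so the dihydropyranone is formed last and under acid.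

2. Step 7. The dianion may attack the alkyl C–O carbon of the lactone (SN2) instead of the acyl carbon, may enolise the lactone (followed by β-elimination), or the triketide may cyclise through its enol oxygen onto the ester. The fallback sets out from 12 and comes back at 15. Lactone 12 is opened with MeNHOMe·HCl/Me2AlCl to (3R)-3-hydroxy-N-methoxy-N-methylbutanamide F4, which is silylated (TBSCl, imidazole) to (3R)-3-[(tert-butyldimethylsilyl)oxy]-N-methoxy-N-methylbutanamide F5. Dianion 13 (from 11) is acylated by F5 to methyl (7R)-7-[(tert-butyldimethylsilyl)oxy]-3,5-dioxooctanoate F6, and aqueous HF in MeCN removes the silyl group and cyclodehydrates to 15.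

3. Step 4. The cuprate may attack the non-benzylic carbon (the ortho methyl hinders the benzylic site), or lithium-ion-assisted ionisation of the aryl epoxide may cause rearrangement and loss of stereospecificity.

**Further compounds**

F1 | step 8 | 3-acetyl-7-hydroxy-5-[(2R,3S)-3-hydroxybutan-2-yl]-6,8-dimethyl-2H-chromen-2-one | CC(=O)c1cc2c([C@@H](C)[C@H](C)O)c(C)c(O)c(C)c2oc1=O
F2 | step 8 | 3-acetyl-7-[(tert-butyldimethylsilyl)oxy]-5-{(2R,3S)-3-[(tert-butyldimethylsilyl)oxy]butan-2-yl}-6,8-dimethyl-2H-chromen-2-one | CC(=O)c1cc2c([C@@H](C)[C@H](C)O[Si](C)(C)C(C)(C)C)c(C)c(O[Si](C)(C)C(C)(C)C)c(C)c2oc1=O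
F3 | step 8 | 7-[(tert-butyldimethylsilyl)oxy]-5-{(2R,3S)-3-[(tert-butyldimethylsilyl)oxy]butan-2-yl}-3-[(5R)-5-hydroxy-3-oxohexanoyl]-6,8-dimethyl-2H-chromen-2-one | C[C@@H](O)CC(=O)CC(=O)c1cc2c([C@@H](C)[C@H](C)O[Si](C)(C)C(C)(C)C)c(C)c(O[Si](C)(C)C(C)(C)C)c(C)c2oc1=O
F4 | step 7 | (3R)-3-hydroxy-N-methoxy-N-methylbutanamide | C[C@@H](O)CC(=O)N(C)OC
F5 | step 7 | (3R)-3-[(tert-butyldimethylsilyl)oxy]-N-methoxy-N-methylbutanamide | C[C@@H](O[Si](C)(C)C(C)(C)C)CC(=O)N(C)OC
F6 | step 7 | methyl (7R)-7-[(tert-butyldimethylsilyl)oxy]-3,5-dioxooctanoate | COC(=O)CC(=O)CC(=O)C[C@@H](C)O[Si](C)(C)C(C)(C)C
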